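**Plan**
The retrosynthesis first cuts the nineteen O-alkyl bonds, then the two ring C–O–ring B ether bonds (twofold copper coupling onto a ring A–ring B dibromide), then the ring D–O–ring C ether bond.
What remains is the ring D–ring E biaryl. Ring D has para oxygens at C1 and C4, further oxygens at C2 and C6, the ring E aryl at C5 and hydrogen at C3. A squarate-derived 2-aryl-3-alkoxy-4-(1-alkoxyvinyl)-4-silyloxycyclobutenone gives exactly this pattern on ring expansion, so ring D is cut at C3–C4.
Forward: 2,4,6-trimethoxyphenyllithium (ring E) and then 1-ethoxyvinyllithium are added to diisopropyl squarate; thermolysis closes ring D; O-4 is methylated, O-1 is desilylated and arylated with a ring C bromide; debenzylation gives the arm phenol.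
Ring A is joined to ring B by a Chan–Lam coupling, two arms are attached to ring B, and BBr3 frees all nineteen hydroxyl groups.
Stereochemistry: the target has no stereocentre and no stable chiral axis (ring E is symmetrically substituted). The quaternary carbinol carbon of the cyclobutenone is racemic and becomes an aromatic carbon in the ring expansion.

Key step: step 3

Remark: rings are lettered A (3,5-dioxyphenyl), B (central 1,2,3,5-tetraoxy ring), C (the two 1,4-dioxy-2,6-dioxy rings), D (the two pentasubstituted biaryl rings, C1 bearing the oxygen to ring C) and E (the two 2,4,6-trioxyphenyl rings); compounds 16, 20 and 21 are assumed to be purchasable.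

**Route**

Step 1
Reactants: 1 1,3,5-trimethoxybenzene; 2 diisopropyl squarate
Product: 6 3-isopropoxy-4-(2,4,6-trimethoxyphenyl)cyclobut-3-ene-1,2-dione, via 2,4,6-trimethoxyphenyllithium 3 (not isolated), via lithium alkoxide adduct 4 (not isolated), via adduct trifluoroacetate 5 (not isolated)
Conditions: n-BuLi, THF, 0 °C to rt; added to 2, THF, −78 °C; (CF3CO)2O, −78 °C; aq NH4Cl
Reagents that add atoms: water, O
Why: Directed ortho-lithiation of 1 between two methoxy groups gives 3, whose 1,2-addition to one carbonyl of 2 followed by trifluoroacetylation and hydrolytic work-up ionises the aryl- and enol-ether-stabilised carbinol position and expels isopropanol, the standard organolithium addition and acid-induced carbonyl transposition route from squarates to 3-alkoxy-4-arylcyclobutenediones.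

Step 2
Reactants: 6 3-isopropoxy-4-(2,4,6-trimethoxyphenyl)cyclobut-3-ene-1,2-dione; 7 ethyl vinyl ether
Product: 10 4-(tert-butyldimethylsilyloxy)-4-(1-ethoxyvinyl)-3-isopropoxy-2-(2,4,6-trimethoxyphenyl)cyclobut-2-en-1-one (racemic), via 1-ethoxyvinyllithium 8 (not isolated), via lithium cyclobutenolate 9 (not isolated)
Conditions: 7, t-BuLi, THF, −78 to 0 °C; 6, THF, −78 °C; TBSOTf, −78 to 0 °C; aq NaHCO3
Reagents that add atoms: tert-butyldimethylsilyl triflate, CC(C)(C)[Si](C)(C)OS(=O)(=O)C(F)(F)F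
Why: α-Lithiated ethyl vinyl ether 8 should add 1,2 to the ketone-like carbonyl flanking the isopropoxy-bearing carbon and not to the vinylogous ester carbonyl flanking the aryl-bearing carbon (the di-ortho-substituted aryl ring is twisted and donates little), and the cold alkoxide 9 is trapped by the silyl triflate before it can ring-open, a regioselective carbonyl addition to a 3-alkoxycyclobutenedione with in situ O-silylation that leaves the new quaternary carbon racemic.

Step 3
Reactants: 10 4-(tert-butyldimethylsilyloxy)-4-(1-ethoxyvinyl)-3-isopropoxy-2-(2,4,6-trimethoxyphenyl)cyclobut-2-en-1-one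
Product: 13 4-(tert-butyldimethylsilyloxy)-5-ethoxy-3-isopropoxy-2-(2,4,6-trimethoxyphenyl)phenol, via dienylketene 11 (not isolated), via cyclohexadienone tautomer 12 (not isolated)
Conditions: PhMe (degassed), 110 °C
Reagents that add atoms: none
Why: Heating opens the cyclobutenone by a thermal 4π conrotatory electrocyclic cleavage of the C1–C4 bond to the (Z)-dienylketene 11. A thermal 6π disrotatory electrocyclisation then joins the ketene carbon to the terminal CH2 of the ethoxyvinyl group, which closes ring D as a six-membered carbocycle (the ring D C3–C4 bond) with ring E already on C5, and tautomerisation of dienone 12 gives the phenol. The closest known reaction type is the Moore rearrangement of 4-alkenyl-4-silyloxycyclobutenones to monoprotected hydroquinones. No stereocentre is formed, and the racemic quaternary carbon of 10 becomes aromatic C1 of ring D. The selectivity needed is torquoselectivity: the silyloxy donor on the quaternary carbon rotates outward, which turns the ethoxyvinyl group inward toward the ketene so that ring closure outruns intermolecular ketene reactions. The two hydroquinone oxygens stay differentiated because the silyl group remains on O-1, para to the new free O-4 hydroxyl, while the order of the two organolithium additions has already placed isopropoxy at C6, ethoxy at C2 and the aryl at C5.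

Step 4
Reactants: 13 4-(tert-butyldimethylsilyloxy)-5-ethoxy-3-isopropoxy-2-(2,4,6-trimethoxyphenyl)phenol
Product: 14 tert-butyl[6-ethoxy-2-isopropoxy-4-methoxy-3-(2,4,6-trimethoxyphenyl)phenoxy]dimethylsilane
Conditions: MeI, K2CO3, acetone, 40 °C
Reagents that add atoms: iodomethane, CI
Why: Williamson etherification of the only free phenol (O-4), the silyl ether at O-1 being shielded by its two ortho alkoxy groups against the mild anhydrous base.

Step 5
Reactants: 14 tert-butyl[6-ethoxy-2-isopropoxy-4-methoxy-3-(2,4,6-trimethoxyphenyl)phenoxy]dimethylsilane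
Product: 15 6-ethoxy-2-isopropoxy-4-methoxy-3-(2,4,6-trimethoxyphenyl)phenol
Conditions: Bu4NF, AcOH, THF, 0 °C to rt
Reagents that add atoms: none
Why: Fluoride-mediated cleavage of the aryl silyl ether, buffered with acetic acid so that the electron-rich phenol is released in neutral form and none of the alkyl ethers is touched.

Step 6
Reactants: 16 4-bromo-2,6-dimethoxyphenol
Product: 17 2-(benzyloxy)-5-bromo-1,3-dimethoxybenzene
Conditions: BnBr, K2CO3, DMF, rt
Reagents that add atoms: benzyl bromide, BrCc1ccccc1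
Why: Williamson benzylation puts on the ring C oxygen the one protecting group that can later be removed without touching methyl, ethyl or isopropyl ethers.

Step 7
Reactants: 15 6-ethoxy-2-isopropoxy-4-methoxy-3-(2,4,6-trimethoxyphenyl)phenol; 17 2-(benzyloxy)-5-bromo-1,3-dimethoxybenzene
Product: 18 2-(benzyloxy)-5-[6-ethoxy-2-isopropoxy-4-methoxy-3-(2,4,6-trimethoxyphenyl)phenoxy]-1,3-dimethoxybenzene
Conditions: CuI (cat.), picolinic acid, K3PO4, DMSO, 100 °C, Ar
Reagents that add atoms: none
Why: Ullmann-type copper-catalysed diaryl ether coupling with the picolinic acid ligand system, which is known to tolerate di-ortho-substituted phenols, and here the bromide carbon has two ortho hydrogens so that the steric load lies on one partner only.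

Step 8
Reactants: 18 2-(benzyloxy)-5-[6-ethoxy-2-isopropoxy-4-methoxy-3-(2,4,6-trimethoxyphenyl)phenoxy]-1,3-dimethoxybenzene
Product: 19 4-[6-ethoxy-2-isopropoxy-4-methoxy-3-(2,4,6-trimethoxyphenyl)phenoxy]-2,6-dimethoxyphenol (arm phenol)
Conditions: H2 (1 atm), 10% Pd/C, EtOAc/MeOH, rt
Reagents that add atoms: none
Why: Catalytic hydrogenolysis of the benzyl ether, to which diaryl ethers and alkyl aryl ethers are inert and for which no halogen is left in the molecule.

Step 9
Reactants: 20 2,6-dibromo-4-methoxyphenol; 21 3,5-dimethoxyphenylboronic acid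
Product: 22 1,3-dibromo-2-(3,5-dimethoxyphenoxy)-5-methoxybenzene (ring A–ring B hub)
Conditions: Cu(OAc)2, pyridine, 4 Å MS, CH2Cl2, air, rt
Reagents that add atoms: none
Why: Chan–Lam oxidative coupling of a phenol with an arylboronic acid at room temperature, which is known to accept 2,6-dihalophenols and leaves both C–Br bonds intact because no low-valent metal able to insert into them is present; air serves as terminal oxidant so the copper salt ends in its divalent form.

Step 10
Reactants: 22 1,3-dibromo-2-(3,5-dimethoxyphenoxy)-5-methoxybenzene; 19 4-[6-ethoxy-2-isopropoxy-4-methoxy-3-(2,4,6-trimethoxyphenyl)phenoxy]-2,6-dimethoxyphenol (two molecules react)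
Product: 23 2-(3,5-dimethoxyphenoxy)-5-methoxy-1,3-bis{4-[6-ethoxy-2-isopropoxy-4-methoxy-3-(2,4,6-trimethoxyphenyl)phenoxy]-2,6-dimethoxyphenoxy}benzene (fully O-alkylated octamer)
Conditions: 19 (2.4 equiv), CuI (cat.), picolinic acid, K3PO4, DMSO, 110 °C, Ar
Reagents that add atoms: none
Why: Twofold Ullmann-type diaryl ether coupling under the same picolinic acid conditions, each bromide having only one ortho substituent, with the arm phenol in excess to drive the second coupling.

Step 11
Reactants: 23 fully O-alkylated octamer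
Product: 24 3,5-bis{2,6-dihydroxy-4-[2,4,6-trihydroxy-3-(2,4,6-trihydroxyphenyl)phenoxy]phenoxy}-4-(3,5-dihydroxyphenoxy)phenol (CNP0227063.0)
Conditions: BBr3 (excess), CH2Cl2, −78 °C to rt; H2O, 0 °C
Reagents that add atoms: none
Why: Lewis acid ether cleavage with BBr3 removes methyl, ethyl and isopropyl groups alike while diaryl ether and biaryl bonds are inert, and keeping the mixture at or below room temperature avoids acid-driven dehydration of the ring D–ring E hydroxyls to a dibenzofuran.

**Compound list**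
1 | 1,3,5-trimethoxybenzene | COc1cc(OC)cc(OC)c1 | starting material
2 | diisopropyl squarate (3,4-diisopropoxycyclobut-3-ene-1,2-dione) | CC(C)OC1=C(OC(C)C)C(=O)C1=O | starting material
3 | 2,4,6-trimethoxyphenyllithium | [Li]c1c(OC)cc(OC)cc1OC | intermediate
4 | lithium 2,3-diisopropoxy-4-oxo-1-(2,4,6-trimethoxyphenyl)cyclobut-2-en-1-olate (racemic) | [Li+].[O-]C1(c2c(OC)cc(OC)cc2OC)C(OC(C)C)=C(OC(C)C)C1=O | intermediate
5 | 2,3-diisopropoxy-4-oxo-1-(2,4,6-trimethoxyphenyl)cyclobut-2-en-1-yl trifluoroacetate (racemic) | O=C(OC1(c2c(OC)cc(OC)cc2OC)C(OC(C)C)=C(OC(C)C)C1=O)C(F)(F)F | intermediate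
6 | 3-isopropoxy-4-(2,4,6-trimethoxyphenyl)cyclobut-3-ene-1,2-dione | CC(C)OC1=C(c2c(OC)cc(OC)cc2OC)C(=O)C1=O | intermediate
7 | ethyl vinyl ether | C=COCC | starting material
8 | 1-ethoxyvinyllithium | [Li]C(=C)OCC | intermediate
9 | lithium 1-(1-ethoxyvinyl)-2-isopropoxy-4-oxo-3-(2,4,6-trimethoxyphenyl)cyclobut-2-en-1-olate (racemic) | [Li+].[O-]C1(C(=C)OCC)C(OC(C)C)=C(c2c(OC)cc(OC)cc2OC)C1=O | intermediate
10 | 4-(tert-butyldimethylsilyloxy)-4-(1-ethoxyvinyl)-3-isopropoxy-2-(2,4,6-trimethoxyphenyl)cyclobut-2-en-1-one (racemic) | CCOC(=C)C1(O[Si](C)(C)C(C)(C)C)C(OC(C)C)=C(c2c(OC)cc(OC)cc2OC)C1=O | intermediate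
11 | (Z)-dienylketene: 4-(tert-butyldimethylsilyloxy)-5-ethoxy-3-isopropoxy-2-(2,4,6-trimethoxyphenyl)hexa-1,3,5-trien-1-one, ketene and ethoxyvinyl groups cis | C=C(OCC)/C(O[Si](C)(C)C(C)(C)C)=C(OC(C)C)\C(=C=O)c1c(OC)cc(OC)cc1OC | intermediate
12 | 4-(tert-butyldimethylsilyloxy)-5-ethoxy-3-isopropoxy-2-(2,4,6-trimethoxyphenyl)cyclohexa-2,4-dien-1-one | O=C1CC(OCC)=C(O[Si](C)(C)C(C)(C)C)C(OC(C)C)=C1c1c(OC)cc(OC)cc1OC | intermediate
13 | 4-(tert-butyldimethylsilyloxy)-5-ethoxy-3-isopropoxy-2-(2,4,6-trimethoxyphenyl)phenol | CCOc1cc(O)c(-c2c(OC)cc(OC)cc2OC)c(OC(C)C)c1O[Si](C)(C)C(C)(C)C | intermediate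
14 | tert-butyl[6-ethoxy-2-isopropoxy-4-methoxy-3-(2,4,6-trimethoxyphenyl)phenoxy]dimethylsilane | CCOc1cc(OC)c(-c2c(OC)cc(OC)cc2OC)c(OC(C)C)c1O[Si](C)(C)C(C)(C)C | intermediate
15 | 6-ethoxy-2-isopropoxy-4-methoxy-3-(2,4,6-trimethoxyphenyl)phenol | CCOc1cc(OC)c(-c2c(OC)cc(OC)cc2OC)c(OC(C)C)c1O | intermediate
16 | 4-bromo-2,6-dimethoxyphenol | COc1cc(Br)cc(OC)c1O | starting material
17 | 2-(benzyloxy)-5-bromo-1,3-dimethoxybenzene | COc1cc(Br)cc(OC)c1OCc1ccccc1 | intermediate
18 | 2-(benzyloxy)-5-[6-ethoxy-2-isopropoxy-4-methoxy-3-(2,4,6-trimethoxyphenyl)phenoxy]-1,3-dimethoxybenzene | CCOc1cc(OC)c(-c2c(OC)cc(OC)cc2OC)c(OC(C)C)c1Oc1cc(OC)c(OCc2ccccc2)c(OC)c1 | intermediate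
19 | 4-[6-ethoxy-2-isopropoxy-4-methoxy-3-(2,4,6-trimethoxyphenyl)phenoxy]-2,6-dimethoxyphenol | CCOc1cc(OC)c(-c2c(OC)cc(OC)cc2OC)c(OC(C)C)c1Oc1cc(OC)c(O)c(OC)c1 | intermediate
20 | 2,6-dibromo-4-methoxyphenol | COc1cc(Br)c(O)c(Br)c1 | starting material
21 | 3,5-dimethoxyphenylboronic acid | COc1cc(OC)cc(B(O)O)c1 | starting material
22 | 1,3-dibromo-2-(3,5-dimethoxyphenoxy)-5-methoxybenzene | COc1cc(OC)cc(Oc2c(Br)cc(OC)cc2Br)c1 | intermediate
23 | 2-(3,5-dimethoxyphenoxy)-5-methoxy-1,3-bis{4-[6-ethoxy-2-isopropoxy-4-methoxy-3-(2,4,6-trimethoxyphenyl)phenoxy]-2,6-dimethoxyphenoxy}benzene | COc1cc(OC)cc(Oc2c(Oc3c(OC)cc(Oc4c(OCC)cc(OC)c(-c5c(OC)cc(OC)cc5OC)c4OC(C)C)cc3OC)cc(OC)cc2Oc2c(OC)cc(Oc3c(OCC)cc(OC)c(-c4c(OC)cc(OC)cc4OC)c3OC(C)C)cc2OC)c1 | intermediate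
24 | 3,5-bis{2,6-dihydroxy-4-[2,4,6-trihydroxy-3-(2,4,6-trihydroxyphenyl)phenoxy]phenoxy}-4-(3,5-dihydroxyphenoxy)phenol (CNP0227063.0) | Oc1cc(O)cc(Oc2c(Oc3c(O)cc(Oc4c(O)cc(O)c(-c5c(O)cc(O)cc5O)c4O)cc3O)cc(O)cc2Oc2c(O)cc(Oc3c(O)cc(O)c(-c4c(O)cc(O)cc4O)c3O)cc2O)c1 | target

**Count**
Total steps: 11. Longest linear sequence: 9 steps (1, 2, 3, 4, 5, 7, 8, 10, 11); steps 6 and 9 prepare the ring C bromide and the hub.

**Steps most likely to fail**

Step 10. The second C–O bond formation may stall for steric reasons on the crowded 1,2,3-trioxygenated ring B, while reductive loss of bromine consumes the hub and the valuable arm phenol. The fallback sets out from 19 and replaces copper coupling by nucleophilic aromatic substitution on an aldehyde-activated ring B. Two equivalents of 19 and 2,6-difluoro-4-methoxybenzaldehyde (COc1cc(F)c(C=O)c(F)c1; Cs2CO3, DMSO, 120 °C) should give the 2,6-bis(aryloxy)-4-methoxybenzaldehyde F1. Baeyer–Villiger oxidation (mCPBA, CH2Cl2, 0 °C) should give the aryl formate F2, and methanolysis (cat. K2CO3, MeOH) the 2,6-bis(aryloxy)-4-methoxyphenol F3. Chan–Lam coupling of F3 with an excess of the inexpensive boronic acid 21 (Cu(OAc)2, pyridine, 4 Å MS, CH2Cl2, air) then attaches ring A and comes back to the route at 23.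

Step 11. Cleavage of the nineteen ethers may stay incomplete as partly dealkylated borate complexes precipitate, and the very polar, air-sensitive free polyphenol may be lost to oxidation or on chromatography. The fallback sets out from 23: after the BBr3 treatment the crude polyphenol is not purified but peracetylated (Ac2O, pyridine, cat. DMAP, rt) to the nonadecaacetate F4. F4 is stable and can be chromatographed on silica, so under-dealkylated material can be separated and resubmitted. Acid-catalysed methanolysis under argon (HCl from AcCl in MeOH, rt) then releases the free phenols and comes back to the route at 24.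

Step 7. Coupling of the di-ortho-alkoxy phenoxide with an electron-rich bromide may be slow, so that reduction of the bromide and oxidative decay of the phenoxide take over. The fallback sets out from 15 and uses nucleophilic aromatic substitution on 4-fluoro-2,6-dimethoxybenzaldehyde (COc1cc(F)cc(OC)c1C=O; K2CO3, DMF, 120 °C), which should give the diaryl ether aldehyde F5. Baeyer–Villiger oxidation (mCPBA, CH2Cl2, 0 °C) should give the aryl formate F6, and methanolysis (cat. K2CO3, MeOH) comes back to the route at 19, making steps 6 and 8 unnecessary.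

**Further compounds**
F1 | step 10 | 2,6-bis{4-[6-ethoxy-2-isopropoxy-4-methoxy-3-(2,4,6-trimethoxyphenyl)phenoxy]-2,6-dimethoxyphenoxy}-4-methoxybenzaldehyde | O=Cc1c(Oc2c(OC)cc(Oc3c(OCC)cc(OC)c(-c4c(OC)cc(OC)cc4OC)c3OC(C)C)cc2OC)cc(OC)cc1Oc1c(OC)cc(Oc2c(OCC)cc(OC)c(-c3c(OC)cc(OC)cc3OC)c2OC(C)C)cc1OC
F2 | step 10 | 2,6-bis{4-[6-ethoxy-2-isopropoxy-4-methoxy-3-(2,4,6-trimethoxyphenyl)phenoxy]-2,6-dimethoxyphenoxy}-4-methoxyphenyl formate | O=COc1c(Oc2c(OC)cc(Oc3c(OCC)cc(OC)c(-c4c(OC)cc(OC)cc4OC)c3OC(C)C)cc2OC)cc(OC)cc1Oc1c(OC)cc(Oc2c(OCC)cc(OC)c(-c3c(OC)cc(OC)cc3OC)c2OC(C)C)cc1OC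
F3 | step 10 | 2,6-bis{4-[6-ethoxy-2-isopropoxy-4-methoxy-3-(2,4,6-trimethoxyphenyl)phenoxy]-2,6-dimethoxyphenoxy}-4-methoxyphenol | Oc1c(Oc2c(OC)cc(Oc3c(OCC)cc(OC)c(-c4c(OC)cc(OC)cc4OC)c3OC(C)C)cc2OC)cc(OC)cc1Oc1c(OC)cc(Oc2c(OCC)cc(OC)c(-c3c(OC)cc(OC)cc3OC)c2OC(C)C)cc1OC
F4 | step 11 | nonadecaacetate of 24 (every hydroxyl as its acetate) | CC(=O)Oc1cc(OC(C)=O)cc(Oc2c(Oc3c(OC(C)=O)cc(Oc4c(OC(C)=O)cc(OC(C)=O)c(-c5c(OC(C)=O)cc(OC(C)=O)cc5OC(C)=O)c4OC(C)=O)cc3OC(C)=O)cc(OC(C)=O)cc2Oc2c(OC(C)=O)cc(Oc3c(OC(C)=O)cc(OC(C)=O)c(-c4c(OC(C)=O)cc(OC(C)=O)cc4OC(C)=O)c3OC(C)=O)cc2OC(C)=O)c1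
F5 | step 7 | 4-[6-ethoxy-2-isopropoxy-4-methoxy-3-(2,4,6-trimethoxyphenyl)phenoxy]-2,6-dimethoxybenzaldehyde | CCOc1cc(OC)c(-c2c(OC)cc(OC)cc2OC)c(OC(C)C)c1Oc1cc(OC)c(C=O)c(OC)c1
F6 | step 7 | 4-[6-ethoxy-2-isopropoxy-4-methoxy-3-(2,4,6-trimethoxyphenyl)phenoxy]-2,6-dimethoxyphenyl formate | CCOc1cc(OC)c(-c2c(OC)cc(OC)cc2OC)c(OC(C)C)c1Oc1cc(OC)c(OC=O)c(OC)c1
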